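**Plan**

- Retrosynthesis (target numbering): C3–OH ⇐ C3 ketone; the second C4 methyl and C5–H ⇐ the 4-methyl-Δ4-3-ketone; ring B is opened at C5–C6; then C7–C8, the C8 oxygen (vinyl ⇒ methyl ketone), C9–C10, the C8=C9 alkene (metathesis) and C11–C12 are cut, back to 2-methylcyclohexane-1,3-dione and (2E,6E)-farnesyl bromide.
- Forward: ring A is bought and carried as its isobutyl vinylogous ester; the chain C11–C23 together with C9, C8 and the C8 methyl is grown from farnesyl bromide and joined at C9–C10; C8 is completed; ring B closes last through C5–C6; C5, C4 and C3 are then set on the bicyclic enone.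
- Enabling feature: the C3 oxygen of ring A is 1,3 to C5, so ring A can be a vinylogous ester with C5 as carbonyl and C3 as alkoxy carbon. C6 ends a two-carbon arm on carbinol carbon C8, so a C6 carbanion reaches C5 through a six-membered transition state, and acid then moves the carbonyl to C3 with the alkene at C4=C5.
- Stereochemistry: C9 and C10 together in one iridium-catalysed allylation; C8 relayed from C9 (Felkin–Anh); C5 from C10 (axial protonation, trans fusion); C3 from the ring (equatorial alcohol); the E alkenes from farnesyl bromide, SeO2 oxidation of the E methyl, and metathesis.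

Key step: step 12

Remark: the target's numbering is used for every intermediate (decalin C1–C10, ring A = C1–C5 + C10, ring B = C5–C10; C11, C12 … C23 the side chain on C9; C17 the methyl on C8). Compounds 1 and 5, allyl methyl carbonate and all reagents are taken as commercial.

Step 1
Reactants: 1 2-methylcyclohexane-1,3-dione
Product: 2 3-isobutoxy-2-methylcyclohex-2-en-1-one
Conditions: i-BuOH, TsOH (cat.), toluene, reflux, azeotropic removal of water
Reagents that add atoms: 2-methylpropan-1-ol CC(C)CO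
Why: Acid-catalysed enol etherification of a 1,3-dione (vinylogous ester formation) should give the ring A building block in which the future C5 is the carbonyl and the future C3 carries the alkoxy group.

Step 2
Reactants: 2 3-isobutoxy-2-methylcyclohex-2-en-1-one
Product: 4 (±)-3-isobutoxy-2,6-dimethylcyclohex-2-en-1-one, via lithium dienolate 3 (not isolated)
Conditions: LiN(i-Pr)2, THF, −78 °C; then MeI, −78 °C to rt
Reagents that add atoms: iodomethane CI
Why: Kinetic α′-deprotonation of a vinylogous ester and alkylation (Stork–Danheiser alkylation) should place the future C10 methyl; the new centre is racemic and is erased in step 7.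

Step 3
Reactants: 5 (2E,6E)-farnesyl bromide
Product: 6 (5E,9E)-6,10,14-trimethylpentadeca-1,5,9,13-tetraene
Conditions: CH2=CHCH2MgBr, Li2CuCl4 (cat.), THF, −78 to 0 °C
Reagents that add atoms: allylmagnesium bromide C=CC[Mg]Br
Why: Copper-catalysed Grignard coupling at the primary allylic bromide (SN2; the SN2′ path would have to form a quaternary carbon) should make the C11–C12 bond with the E alkenes untouched.

Step 4
Reactants: 6 (5E,9E)-6,10,14-trimethylpentadeca-1,5,9,13-tetraene
Product: 7 (2E,6E,10E)-2,6,10-trimethylpentadeca-2,6,10,14-tetraen-1-ol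
Conditions: SeO2 (cat.), t-BuOOH, salicylic acid (cat.), CH2Cl2, 0 °C to rt
Reagents that add atoms: selenium dioxide O=[Se]=O (oxygen carrier, catalytic); tert-butyl hydroperoxide CC(C)(C)OO (stoichiometric oxygen source)
Why: Catalytic SeO2 allylic oxidation (ene reaction, then [2,3] shift) should prefer the E methyl of the terminal isopropylidene group and give the (E)-allylic alcohol of the target; the monosubstituted vinyl group is inert.

Step 5
Reactants: 7 (2E,6E,10E)-2,6,10-trimethylpentadeca-2,6,10,14-tetraen-1-ol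
Product: 8 triisopropylsilyl ether of 7
Conditions: i-Pr3SiCl, imidazole, DMF, rt
Reagents that add atoms: chlorotriisopropylsilane CC(C)[Si](Cl)(C(C)C)C(C)C
Why: Silylation of the primary alcohol; an all-alkyl silyl ether is chosen because it should survive tert-butyllithium, dilute acid and lithium in ammonia.

Step 6
Reactants: 8 triisopropylsilyl ether of 7
Product: 9 methyl (2E,6E,10E,14E)-7,11,15-trimethyl-16-(triisopropylsilyloxy)hexadeca-2,6,10,14-tetraen-1-yl carbonate
Conditions: allyl methyl carbonate (excess), second-generation Grubbs catalyst (cat.), CH2Cl2, 40 °C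
Reagents that add atoms: allyl methyl carbonate C=CCOC(=O)OC
Why: Olefin cross-metathesis of the only monosubstituted alkene with an unhindered terminal partner should give the linear allylic carbonate, mainly as the E isomer; the trisubstituted alkenes should react far more slowly.

Step 7
Reactants: 4 (±)-3-isobutoxy-2,6-dimethylcyclohex-2-en-1-one; 9 allylic methyl carbonate
Product: 11 (6R)-3-isobutoxy-2,6-dimethyl-6-[(3S,6E,10E,14E)-7,11,15-trimethyl-16-(triisopropylsilyloxy)hexadeca-1,6,10,14-tetraen-3-yl]cyclohex-2-en-1-one, via lithium dienolate 10 (not isolated)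
Conditions: LiN(SiMe3)2, THF, −78 °C; then 9, [Ir(cod)Cl]2 (2 mol %), BINOL-derived N,N-bis(1-phenylethyl)phosphoramidite (4 mol %, enantiomer chosen for S at C9), LiCl, −78 °C to rt
Reagents that add atoms: none
Why: Iridium-catalysed branched-selective allylic alkylation of a prochiral ketone enolate: the allyl–iridium intermediate should be attacked at its substituted terminus, the ligand fixing C9 (S) and the face of the tetrasubstituted dienolate and hence C10 (R); the (9S,10R) pair is the one the target needs, and the minor Z carbonate should react more slowly.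

Step 8
Reactants: 11 allylation product
Product: 12 (6R)-3-isobutoxy-2,6-dimethyl-6-[(3R,6E,10E,14E)-7,11,15-trimethyl-2-oxo-16-(triisopropylsilyloxy)hexadeca-6,10,14-trien-3-yl]cyclohex-2-en-1-one
Conditions: PdCl2 (10 mol %), Cu(OAc)2 (cat.), O2 (1 atm), DMA/H2O, rt
Reagents that add atoms: water O
Why: Wacker-type oxidation of the γ,δ-unsaturated ketone should give the methyl ketone (C8=O with C17 as its methyl) at the only monosubstituted alkene; the trisubstituted alkenes and the vinylogous ester should not react, and C9 is not enolised under these conditions.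

Step 9
Reactants: 12 methyl ketone
Product: 13 (6R)-6-[(3R,4R,7E,11E,15E)-3-hydroxy-3,8,12,16-tetramethyl-17-(triisopropylsilyloxy)heptadeca-1,7,11,15-tetraen-4-yl]-3-isobutoxy-2,6-dimethylcyclohex-2-en-1-one
Conditions: CH2=CHMgBr, CeCl3, THF, −78 °C
Reagents that add atoms: vinylmagnesium bromide C=C[Mg]Br
Why: Organocerium 1,2-addition to the more electrophilic, less hindered of the two carbonyls; Felkin–Anh-type 1,2-induction from C9 (quaternary C10 as the large group anti to the nucleophile, attack past H) should give the 8R carbinol with C6=C7 in place.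

Step 10
Reactants: 13 vinyl carbinol
Product: 15 (6R)-6-[(3R,4R,7E,11E,15E)-1,3-dihydroxy-3,8,12,16-tetramethyl-17-(triisopropylsilyloxy)heptadeca-7,11,15-trien-4-yl]-3-isobutoxy-2,6-dimethylcyclohex-2-en-1-one, via B-alkyl-9-BBN adduct 14 (not isolated)
Conditions: 9-BBN (2.5 equiv), THF, 0 °C to rt; then NaOH, H2O2, 0 °C
Reagents that add atoms: hydrogen peroxide OO
Why: Anti-Markovnikov hydroboration–oxidation with a bulky borane should be selective for the monosubstituted vinyl group over the trisubstituted alkenes and put the oxygen on C6.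

Step 11
Reactants: 15 diol
Product: 16 (6R)-6-[(3R,4R,7E,11E,15E)-3-hydroxy-1-iodo-3,8,12,16-tetramethyl-17-(triisopropylsilyloxy)heptadeca-7,11,15-trien-4-yl]-3-isobutoxy-2,6-dimethylcyclohex-2-en-1-one
Conditions: I2, PPh3, imidazole, CH2Cl2, 0 °C
Reagents that add atoms: iodine II
Why: Appel iodination should convert only the primary alcohol; the tertiary C8 alcohol is too hindered, and imidazole keeps the medium non-acidic for the vinylogous ester.

Step 12
Reactants: 16 iodo alcohol
Product: 19 (4aR,5R,6R)-6-hydroxy-1,4a,6-trimethyl-5-[(3E,7E,11E)-4,8,12-trimethyl-13-(triisopropylsilyloxy)trideca-3,7,11-trien-1-yl]-4,4a,5,6,7,8-hexahydronaphthalen-2(3H)-one, via C6-lithio C8-lithium alkoxide 17 (not isolated), via cyclised dilithium dialkoxide 18 (not isolated)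
Conditions: t-BuLi (3.2 equiv), Et2O/pentane, −78 to 0 °C; then 1 M HCl, THF, 0 °C to rt
Reagents that add atoms: water O
Why: tert-Butyllithium first forms the C8 lithium alkoxide and then exchanges the primary iodide, giving a γ-oxido alkyllithium whose C6 carbanion adds to the C5 carbonyl of the vinylogous ester (6-exo-trig closure of ring B through a six-membered transition state); aqueous acid then hydrolyses the enol ether and eliminates the C5 oxygen, leaving the C3 ketone and the C4=C5 alkene. The closest known reaction type is the Stork–Danheiser addition–transposition, run here intramolecularly after halogen–lithium exchange. No stereocentre made in the closure survives, because C5 becomes trigonal; the step instead needs chemoselectivity (exchange and intramolecular addition faster than attack of tert-butyllithium on the carbonyl or enolisation) and regioselectivity in the elimination. The first should be secured by the hindered, electron-rich C5 carbonyl (quaternary C10 on one side, the C4 methyl on the other) and the proximity of C6, the second by the C3 alkoxy group, which makes C3(=O)–C4=C5 the only conjugated outcome. C8, C9 and C10 are not touched, and the enone formed is the substrate from which C5 and C4 are set in the next step.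

Step 13
Reactants: 19 bicyclic enone
Product: 21 (4aS,5R,6R,8aR)-6-hydroxy-1,1,4a,6-tetramethyl-5-[(3E,7E,11E)-4,8,12-trimethyl-13-(triisopropylsilyloxy)trideca-3,7,11-trien-1-yl]octahydronaphthalen-2(1H)-one, via dilithium enolate-alkoxide 20 (not isolated)
Conditions: Li (2.2 equiv), NH3(l)/THF, −78 °C; then MeI (excess), −78 to −33 °C
Reagents that add atoms: iodomethane CI
Why: Birch-type reductive alkylation of the enone: the C5 carbanion should be protonated axially on the face opposite the C10 methyl (trans fusion, 5R), and the regiodefined C3–C4 lithium enolate is methylated at C4 to give the gem-dimethyl group; isolated alkenes are not reduced.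

Step 14
Reactants: 21 ketone
Product: 22 (1R,2R,4aR,6S,8aS)-2,5,5,8a-tetramethyl-1-[(3E,7E,11E)-4,8,12-trimethyl-13-(triisopropylsilyloxy)trideca-3,7,11-trien-1-yl]decahydronaphthalene-2,6-diol
Conditions: NaBH4, MeOH, 0 °C
Reagents that add atoms: none
Why: Hydride reduction of the 4,4-dimethyl-3-ketone by axial attack from the α-face should give the equatorial 3β (3S) alcohol.

Step 15
Reactants: 22 silyl ether
Product: 23 CNP0200414.2, (1R,2R,4aR,6S,8aS)-1-[(3E,7E,11E)-13-hydroxy-4,8,12-trimethyltrideca-3,7,11-trien-1-yl]-2,5,5,8a-tetramethyldecahydronaphthalene-2,6-diol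
Conditions: n-Bu4NF, THF, rt
Reagents that add atoms: none
Why: Fluoride desilylation of the primary allylic silyl ether frees the last hydroxyl without touching the alkenes or the two ring alcohols.

**Compound list**

1 | 2-methylcyclohexane-1,3-dione | CC1C(=O)CCCC1=O | starting material
2 | 3-isobutoxy-2-methylcyclohex-2-en-1-one | CC1=C(OCC(C)C)CCCC1=O | intermediate
3 | lithium 5-isobutoxy-6-methylcyclohexa-1,5-dien-1-olate | [Li]OC1=CCCC(OCC(C)C)=C1C | intermediate (not isolated)
4 | (±)-3-isobutoxy-2,6-dimethylcyclohex-2-en-1-one | CC1CCC(OCC(C)C)=C(C)C1=O | intermediate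
5 | (2E,6E)-1-bromo-3,7,11-trimethyldodeca-2,6,10-triene (farnesyl bromide) | CC(C)=CCC/C(C)=C/CC/C(C)=C/CBr | starting material
6 | (5E,9E)-6,10,14-trimethylpentadeca-1,5,9,13-tetraene | CC(C)=CCC/C(C)=C/CC/C(C)=C/CCC=C | intermediate
7 | (2E,6E,10E)-2,6,10-trimethylpentadeca-2,6,10,14-tetraen-1-ol | OC/C(C)=C/CC/C(C)=C/CC/C(C)=C/CCC=C | intermediate
8 | triisopropyl{[(2E,6E,10E)-2,6,10-trimethylpentadeca-2,6,10,14-tetraen-1-yl]oxy}silane | CC(C)[Si](C(C)C)(C(C)C)OC/C(C)=C/CC/C(C)=C/CC/C(C)=C/CCC=C | intermediate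
9 | methyl (2E,6E,10E,14E)-7,11,15-trimethyl-16-(triisopropylsilyloxy)hexadeca-2,6,10,14-tetraen-1-yl carbonate | CC(C)[Si](C(C)C)(C(C)C)OC/C(C)=C/CC/C(C)=C/CC/C(C)=C/CC/C=C/COC(=O)OC | intermediate
10 | lithium 5-isobutoxy-2,6-dimethylcyclohexa-1,5-dien-1-olate | [Li]OC1=C(C)CCC(OCC(C)C)=C1C | intermediate (not isolated)
11 | (6R)-3-isobutoxy-2,6-dimethyl-6-[(3S,6E,10E,14E)-7,11,15-trimethyl-16-(triisopropylsilyloxy)hexadeca-1,6,10,14-tetraen-3-yl]cyclohex-2-en-1-one | CC(C)[Si](C(C)C)(C(C)C)OC/C(C)=C/CC/C(C)=C/CC/C(C)=C/CC[C@@H](C=C)[C@@]1(C)CCC(OCC(C)C)=C(C)C1=O | intermediate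
12 | (6R)-3-isobutoxy-2,6-dimethyl-6-[(3R,6E,10E,14E)-7,11,15-trimethyl-2-oxo-16-(triisopropylsilyloxy)hexadeca-6,10,14-trien-3-yl]cyclohex-2-en-1-one | CC(C)[Si](C(C)C)(C(C)C)OC/C(C)=C/CC/C(C)=C/CC/C(C)=C/CC[C@@H](C(C)=O)[C@@]1(C)CCC(OCC(C)C)=C(C)C1=O | intermediate
13 | (6R)-6-[(3R,4R,7E,11E,15E)-3-hydroxy-3,8,12,16-tetramethyl-17-(triisopropylsilyloxy)heptadeca-1,7,11,15-tetraen-4-yl]-3-isobutoxy-2,6-dimethylcyclohex-2-en-1-one | CC(C)[Si](C(C)C)(C(C)C)OC/C(C)=C/CC/C(C)=C/CC/C(C)=C/CC[C@@H]([C@](C)(O)C=C)[C@@]1(C)CCC(OCC(C)C)=C(C)C1=O | intermediate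
14 | B-alkyl-9-BBN adduct of 13 (boron on C6) | CC(C)[Si](C(C)C)(C(C)C)OC/C(C)=C/CC/C(C)=C/CC/C(C)=C/CC[C@@H]([C@](C)(O)CCB2C3CCCC2CCC3)[C@@]1(C)CCC(OCC(C)C)=C(C)C1=O | intermediate (not isolated)
15 | (6R)-6-[(3R,4R,7E,11E,15E)-1,3-dihydroxy-3,8,12,16-tetramethyl-17-(triisopropylsilyloxy)heptadeca-7,11,15-trien-4-yl]-3-isobutoxy-2,6-dimethylcyclohex-2-en-1-one | CC(C)[Si](C(C)C)(C(C)C)OC/C(C)=C/CC/C(C)=C/CC/C(C)=C/CC[C@@H]([C@](C)(O)CCO)[C@@]1(C)CCC(OCC(C)C)=C(C)C1=O | intermediate
16 | (6R)-6-[(3R,4R,7E,11E,15E)-3-hydroxy-1-iodo-3,8,12,16-tetramethyl-17-(triisopropylsilyloxy)heptadeca-7,11,15-trien-4-yl]-3-isobutoxy-2,6-dimethylcyclohex-2-en-1-one | CC(C)[Si](C(C)C)(C(C)C)OC/C(C)=C/CC/C(C)=C/CC/C(C)=C/CC[C@@H]([C@](C)(O)CCI)[C@@]1(C)CCC(OCC(C)C)=C(C)C1=O | intermediate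
17 | C6-lithio C8-lithium alkoxide derived from 16 | CC(C)[Si](C(C)C)(C(C)C)OC/C(C)=C/CC/C(C)=C/CC/C(C)=C/CC[C@@H]([C@](C)(O[Li])CC[Li])[C@@]1(C)CCC(OCC(C)C)=C(C)C1=O | intermediate (not isolated)
18 | cyclised dilithium dialkoxide (C5–OLi, C8–OLi; ring B closed, C3 enol ether intact) | CC(C)[Si](C(C)C)(C(C)C)OC/C(C)=C/CC/C(C)=C/CC/C(C)=C/CC[C@@H]1[C@@]2(C)CCC(OCC(C)C)=C(C)C2(O[Li])CC[C@@]1(C)O[Li] | intermediate (not isolated)
19 | (4aR,5R,6R)-6-hydroxy-1,4a,6-trimethyl-5-[(3E,7E,11E)-4,8,12-trimethyl-13-(triisopropylsilyloxy)trideca-3,7,11-trien-1-yl]-4,4a,5,6,7,8-hexahydronaphthalen-2(3H)-one | CC(C)[Si](C(C)C)(C(C)C)OC/C(C)=C/CC/C(C)=C/CC/C(C)=C/CC[C@@H]1[C@@]2(C)CCC(=O)C(C)=C2CC[C@@]1(C)O | intermediate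
20 | dilithium C3 enolate / C8 alkoxide of the trans-fused 4-methyl ketone | CC(C)[Si](C(C)C)(C(C)C)OC/C(C)=C/CC/C(C)=C/CC/C(C)=C/CC[C@@H]1[C@@]2(C)CCC(O[Li])=C(C)[C@@H]2CC[C@@]1(C)O[Li] | intermediate (not isolated)
21 | (4aS,5R,6R,8aR)-6-hydroxy-1,1,4a,6-tetramethyl-5-[(3E,7E,11E)-4,8,12-trimethyl-13-(triisopropylsilyloxy)trideca-3,7,11-trien-1-yl]octahydronaphthalen-2(1H)-one | CC(C)[Si](C(C)C)(C(C)C)OC/C(C)=C/CC/C(C)=C/CC/C(C)=C/CC[C@@H]1[C@@]2(C)CCC(=O)C(C)(C)[C@@H]2CC[C@@]1(C)O | intermediate
22 | (1R,2R,4aR,6S,8aS)-2,5,5,8a-tetramethyl-1-[(3E,7E,11E)-4,8,12-trimethyl-13-(triisopropylsilyloxy)trideca-3,7,11-trien-1-yl]decahydronaphthalene-2,6-diol | CC(C)[Si](C(C)C)(C(C)C)OC/C(C)=C/CC/C(C)=C/CC/C(C)=C/CC[C@@H]1[C@@]2(C)CC[C@H](O)C(C)(C)[C@@H]2CC[C@@]1(C)O | intermediate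
23 | CNP0200414.2, (1R,2R,4aR,6S,8aS)-1-[(3E,7E,11E)-13-hydroxy-4,8,12-trimethyltrideca-3,7,11-trien-1-yl]-2,5,5,8a-tetramethyldecahydronaphthalene-2,6-diol | C/C(=C\CC/C(C)=C/CC/C(C)=C/CC[C@@H]1[C@@]2(C)CC[C@H](O)C(C)(C)[C@@H]2CC[C@@]1(C)O)CO | target

**Count**

Total step count: 15. Longest linear sequence: 13 steps (steps 3 to 15, from 5); steps 1 and 2 form the two-step ring A branch.

**Steps most likely to fail**

Step 7. The allylation may go wrong through attack at the unsubstituted allyl terminus, low or wrong diastereoselection at C9/C10, or proton transfer from the product's γ-position to the dienolate. The fallback generates the enolate regiospecifically under neutral conditions and sets out from 2 and 9. Methanolysis of 9 (K2CO3, MeOH) gives the allylic alcohol F1, and 1,1′-carbonyldiimidazole converts it into the imidazole-1-carboxylate F2. C-acylation of the lithium dienolate of 2 (LiN(i-Pr)2, THF, −78 °C) with F2 gives the β-keto ester F3, and methylation (MeI, Cs2CO3, MeCN) gives the α-methyl β-keto ester F4. Iridium-catalysed decarboxylative allylation of F4 ([Ir(cod)Cl]2, the same phosphoramidite, THF) then releases CO2 and should recombine the ion pair at the substituted allyl terminus, returning to the route at 11.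

Step 12. The closure may fail through enolisation of the vinylogous ester by the alkyllithium (simple reduction of C6–I after work-up) or competing attack of tert-butyllithium on the carbonyl. The fallback uses the C8 hydroxyl as a temporary ring and sets out from 16. Acid-catalysed intramolecular trans-etherification (TsOH cat., benzene, loss of isobutanol) should give the cyclic vinylogous ester F5, in which C8–O sits on C5 and the carbonyl is at C3. Radical cyclisation (Bu3SnH, AIBN, benzene, 80 °C) lets the C6 radical add to C5 in a 5-exo conjugate addition and gives the 7-oxabicyclo[2.2.1]heptane ketone F6. β-Elimination of the bridging alkoxide (DBU, THF) opens the temporary ring and returns to the route at 19.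

Step 9. The vinyl addition may show poor facial selectivity at C8 or be diverted by enolisation and aldol closure of the 1,4-diketone. The fallback replaces substrate control by reagent control and sets out from 12. Horner–Wadsworth–Emmons olefination (triethyl phosphonoacetate, NaH, THF) gives the (E)-enoate F7, and (i-Bu)2AlH at −78 °C reduces the ester to the (E)-allylic alcohol F8. Sharpless asymmetric epoxidation (Ti(Oi-Pr)4, L-(+)-diethyl tartrate, t-BuOOH) should give the epoxy alcohol F9 with the oxygen on the face that makes C8 S. NaAlH2(OCH2CH2OMe)2 then delivers hydride to C7 of the 2,3-epoxy alcohol and returns to the route at diol 15, bypassing 13 and 14.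

**Further compounds**

F1 | step 7 | (2E,6E,10E,14E)-7,11,15-trimethyl-16-(triisopropylsilyloxy)hexadeca-2,6,10,14-tetraen-1-ol | CC(C)[Si](C(C)C)(C(C)C)OC/C(C)=C/CC/C(C)=C/CC/C(C)=C/CC/C=C/CO
F2 | step 7 | (2E,6E,10E,14E)-7,11,15-trimethyl-16-(triisopropylsilyloxy)hexadeca-2,6,10,14-tetraen-1-yl imidazole-1-carboxylate | CC(C)[Si](C(C)C)(C(C)C)OC/C(C)=C/CC/C(C)=C/CC/C(C)=C/CC/C=C/COC(=O)n1ccnc1
F3 | step 7 | (2E,6E,10E,14E)-7,11,15-trimethyl-16-(triisopropylsilyloxy)hexadeca-2,6,10,14-tetraen-1-yl 4-isobutoxy-3-methyl-2-oxocyclohex-3-ene-1-carboxylate | CC(C)[Si](C(C)C)(C(C)C)OC/C(C)=C/CC/C(C)=C/CC/C(C)=C/CC/C=C/COC(=O)C1CCC(OCC(C)C)=C(C)C1=O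
F4 | step 7 | (2E,6E,10E,14E)-7,11,15-trimethyl-16-(triisopropylsilyloxy)hexadeca-2,6,10,14-tetraen-1-yl (±)-4-isobutoxy-1,3-dimethyl-2-oxocyclohex-3-ene-1-carboxylate | CC(C)[Si](C(C)C)(C(C)C)OC/C(C)=C/CC/C(C)=C/CC/C(C)=C/CC/C=C/COC(=O)C1(C)CCC(OCC(C)C)=C(C)C1=O
F5 | step 12 | cyclic vinylogous ester: C8–O–C5 dihydrofuran fused to ring A (C3 ketone, C4=C5), C8 bearing methyl and 2-iodoethyl, C9 bearing the silylated chain | CC(C)[Si](C(C)C)(C(C)C)OC/C(C)=C/CC/C(C)=C/CC/C(C)=C/CC[C@@H]1[C@@]2(C)CCC(=O)C(C)=C2O[C@]1(C)CCI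
F6 | step 12 | 5,8-epoxy-bridged (7-oxabicyclo[2.2.1]heptane) 4-methyl-3-ketone with ring B closed | CC(C)[Si](C(C)C)(C(C)C)OC/C(C)=C/CC/C(C)=C/CC/C(C)=C/CC[C@@H]1[C@@]2(C)CCC(=O)C(C)C23CC[C@@]1(C)O3
F7 | step 9 | ethyl (E)-enoate from 12 (C8(Me)=C7H–CO2Et on C9) | CC(C)[Si](C(C)C)(C(C)C)OC/C(C)=C/CC/C(C)=C/CC/C(C)=C/CC[C@@H](/C(C)=C/C(=O)OCC)[C@@]1(C)CCC(OCC(C)C)=C(C)C1=O
F8 | step 9 | (E)-allylic alcohol from F7 (C8(Me)=C7H–CH2OH on C9) | CC(C)[Si](C(C)C)(C(C)C)OC/C(C)=C/CC/C(C)=C/CC/C(C)=C/CC[C@@H](/C(C)=C/CO)[C@@]1(C)CCC(OCC(C)C)=C(C)C1=O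
F9 | step 9 | 7,8-epoxy alcohol from F8 (trans epoxide, oxygen on the face giving 8S) | CC(C)[Si](C(C)C)(C(C)C)OC/C(C)=C/CC/C(C)=C/CC/C(C)=C/CC[C@@H]([C@]2(C)O[C@H]2CO)[C@@]1(C)CCC(OCC(C)C)=C(C)C1=O
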